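All runs come from a simulation with constants of no real substance, noise included.

In a one-step world, where free monomer does nothing but enter chains on a fixed number of living ends, the amount left falls by the same factor every minute, so you can count a run in powers of ten. The question is how many powers of ten alpha and beta get, and what that does to chain length.

in all of them: initiator 2.5 mol%

| run | free monomer | protic impurity | remark | time |
|---|---|---|---|---|
| Saturday's | 0.089 M | 0.010 M | run made earlier |  |
| Friday's | 0.29 M | 0.010 M | run made earlier |  |
| alpha | 0.20 M | 0.0100 M |  | 50 min |
| beta | 0.060 M | 0.0100 M |  | 50 min |

| run | time / min | monomer in chains / % | free monomer / % |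
|---|---|---|---|
| Saturday's | 2.00 | 6.4 | 88.3 |
| Saturday's | 5.00 | 14.0 | 78.1 |
| Saturday's | 10.0 | 21.5 | 67.5 |
| Saturday's | 25.0 | 40.7 | 48.2 |
| Friday's | 2.00 | 20.4 | 76.2 |
| Friday's | 5.00 | 42.0 | 54.6 |
| Friday's | 10.0 | 62.8 | 32.5 |
| Friday's | 25.0 | 85.3 | 12.1 |

(readings scatter by 0.5 percentage points)

- the average divides the monomer in chains by the number of chains begun, living and dead together
- the earlier runs were read with a standard deviation of 0.5 percentage points
- what may be going on: free monomer + initiator -> living end + monomer in chains; free monomer + living end -> monomer in chains + living end; monomer in chains + living end -> free monomer + living end; protic impurity + free monomer -> quenched substrate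
- the earlier runs do not show the number of chains; that part of a forecast is a guess

1. which of the two ends with the longer chains by the average number of monomer units in a chain (chains begun, living or dead) ("neither" if they lie within 10%) (alpha / beta / neither)
2. average number of monomer units in a chain (chains begun, living or dead) at the end, alpha
3. average number of monomer units in a chain (chains begun, living or dead) at the end, beta

The real flask needs three corrections, and this reckoning is mine. First, at 10.0 min Saturday's run is missing 0.00979 M of free monomer, which matches its protic impurity, so I take one free monomer per impurity off the start. Second, I assume each initiator promptly starts one chain that stays living, which keeps c(living end) constant and makes the loss pseudo-first-order. Third, I let monomer return from chains at a steady rate per living end, so the net loss per living end is a rate constant times the gap between c(free monomer) and a floor.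

Two stretches of the readings give that rate constant and that floor, both as readings with their scatter. Friday's run, from 5.00 min to 10.0 min, loses 1.77 min⁻¹ per living end at a mean of 0.126 M. Saturday's run, from 10.0 min to 25.0 min, loses 0.515 min⁻¹ at 0.0515 M. The line through these points has slope 0.279 M⁻¹ s⁻¹ and reaches zero at a floor of 0.0208 M.

Multiply that slope by c(living end) and the time, then divide by 2.30. For alpha, with 0.00500 M, this gives 1.82. This number, the decades of approach, counts the powers of ten by which the gap shrinks. Beta, with 0.00150 M, gets 0.546.

The starting gap is the charge less impurity, first units and floor: 0.164 M for alpha and 0.0277 M for beta. Alpha keeps 1.51% of its gap and beta 28.4%. Length is one plus the closed gap per chain, so I commit to alpha as the longer, with 33.3 for alpha and 14.2 for beta.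

The forecast, noting that “The rate falls off late, indicating reversibility”, names alpha, with 33 (range 27 to 40) for alpha and 15 (11 to 21) for beta, the latter above my figure.

The longer chains stand in alpha, with an average of 33.4 for alpha and 14.6 for beta. Left until 500 min, beta reaches 19.8. The decades of approach there are 5.46, which leaves hardly any of the gap, so the reckoning gives 19.5.

    free monomer + initiator → living end + monomer in chains (k = 0.530 M⁻¹ s⁻¹)
    free monomer + living end → monomer in chains + living end, rate k2*[living end]*[free monomer] (k = 0.280 M⁻¹ s⁻¹)
    monomer in chains + living end → free monomer + living end, rate k3*[living end] as long as [monomer in chains] is above zero (k = 0.00570 s⁻¹)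
    protic impurity + free monomer → quenched substrate (k = 0.0670 M⁻¹ s⁻¹)

Now give beta's recipe 6.2 mol% of initiator: c(living end) is 0.00372 M, the decades of approach are 1.35, the gap is 0.0255 M, and the length comes to 7.55. The computed flask gives 7.74.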